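## Retrosynthetic overview

Target is (3R,4R,6R,7S,8S,10R). Ring atoms use germacrane numbering C1–C10; C11–C13 are the lactone carbons, C14 is the methyl on C10, and C15 is the methyl on C4.
1. The C8 angelate and C10 acetate come from acylating the keto-diol **26**. The trans-fused 6,12-lactone, including C6, comes from 5-exo iodolactonization of an acrylic acid tethered at C7 onto an (E)-C5=C6 alkene, followed by C5 deiodination.
2. **Key bold step:** an anionic oxy-Cope ring expansion (6→10) of a 1-(Z-2-methoxyvinyl)-2-(Z-propenyl)cyclohexanol. In one operation it forms the C3–C4 bond with both stereocentres, the (E)-C5=C6 alkene and the C1 ketone.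
3. The cyclohexane (C1, C6–C10) comes from (R)-carvone. C7 is retained; C10–O comes from deconjugative α-hydroxylation; C8–O comes from hydroxyl-directed epoxidation and Red-Al opening; C12 comes from Riley oxidation.

Assumptions:
- (Z)-1-Methoxy-2-(tributylstannyl)ethene (**16**) is available by a one-step literature preparation.
- The C1 configuration in **9, 10, 17** is irrelevant, because C1 becomes a ketone.

## Route

**Step 1**
Reactants: **1** (R)-(−)-carvone
Product: **3** (5R)-5-(3-hydroxyprop-1-en-2-yl)-2-methylcyclohex-2-en-1-one ("10-hydroxycarvone")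
Conditions: SeO2 (10 mol%), TBHP, CH2Cl2, 25 °C
Reagents that add atoms: tert-butyl hydroperoxide (**2**), CC(C)(C)OO (O transfer)
Why: Riley allylic oxidation (ene/[2,3]) occurs at the accessible isopropenyl methyl (C12) rather than the deactivated enone ring, giving the C12 oxidation level; C7 is untouched.

**Step 2**
Reactants: **3**
Product: **5** (5R)-5-[3-(TBSO)prop-1-en-2-yl]-2-methylcyclohex-2-en-1-one
Conditions: TBSCl, imidazole, DMF, 0→25 °C
Reagents that add atoms: TBSCl (**4**), CC(C)(C)[Si](C)(C)Cl
Why: Silyl protection of the primary allylic alcohol, so it cannot direct the later vanadium epoxidation.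

**Step 3**
Reactants: **5**
Product: **7** (2R,5S)-2-hydroxy-5-[3-(TBSO)prop-1-en-2-yl]-2-methylcyclohex-3-en-1-one (C10–OH, C8=C9 alkene)
Conditions: KOtBu, tBuOH/THF, 0 °C; then O2, −20 °C; then P(OEt)3
Reagents that add atoms: dioxygen (**6**), O=O
Why: KOtBu gives the thermodynamic extended dienolate by γ-deprotonation at C8. O2 traps it at Cα (C10) anti to the C7 substituent, so O10 ends up trans to C11. P(OEt)3 reduces the hydroperoxide, and the alkene has migrated to C8=C9 (deconjugative α-hydroxylation).

**Step 4**
Reactants: **7**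
Product: **8** C8,C9-epoxide of **7**, with the epoxide oxygen cis to C10–OH
Conditions: VO(acac)2 (5 mol%), TBHP, CH2Cl2, 0 °C
Reagents that add atoms: TBHP (**2**), CC(C)(C)OO
Why: Sharpless–Michaelson hydroxyl-directed epoxidation from the face of the tertiary C10–OH; this sets O8 on the same face as O10 (cis), trans to C11.

**Step 5**
Reactants: **8**
Product: **9** C1,C8,C10-triol (C1 epimeric; C9 is now CH2)
Conditions: Red-Al, THF, 0→25 °C
Reagents that add atoms: none
Why: Red-Al opens a 2,3-epoxy alcohol regioselectively at the proximal carbon (C9) by intramolecular hydride delivery from the C10-alkoxyaluminate, leaving a cis-1,3-diol with C8 configuration retained; the C1 ketone is reduced at the same time and reoxidized later.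

**Step 6**
Reactants: **9**
Product: **10** C8-OTBS, C1-OH, C10-OH
Conditions: TBSCl (1.05 equiv), imidazole, DMF, 0 °C
Reagents that add atoms: TBSCl (**4**), CC(C)(C)[Si](C)(C)Cl
Why: Silylation of the least hindered secondary alcohol (C8); C1–OH is neopentylic and C10–OH is tertiary, so this is a kinetic chemoselective silylation.

**Step 7**
Reactants: **10**
Product: **11** C1 ketone with free C10–OH
Conditions: DMP, NaHCO3, CH2Cl2, 25 °C
Reagents that add atoms: none
Why: Dess–Martin oxidation of the secondary alcohol; no stereocentre is created at C1.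

**Step 8**
Reactants: **11**
Product: **13** C1 ketone with three TBS ethers (C8, C10, C12)
Conditions: TBSOTf, 2,6-lutidine, CH2Cl2, −78→0 °C
Reagents that add atoms: TBSOTf (**12**), CC(C)(C)[Si](C)(C)OS(=O)(=O)C(F)(F)F
Why: Protecting the tertiary α-ketol prevents α-ketol rearrangement under the basic steps that follow.

**Step 9**
Reactants: **13**; **14** (Z)-1-bromopropene
Product: **15** C6-(Z)-propenyl ketone (C6 arm trans to C11)
Conditions: Pd(dba)2, Q-Phos, NaOtBu, toluene, 50 °C
Reagents that add atoms: (Z)-1-bromopropene (**14**), C/C=C\Br (also listed as reactant)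
Why: Pd-catalysed α-alkenylation (Buchwald–Hartwig type) is regiospecific because the quaternary C10 blocks the other α-position; C6 is epimerizable and settles trans to C11 (equatorial).

**Step 10**
Reactants: **15**; **16** (Z)-1-methoxy-2-(tributylstannyl)ethene
Product: **17** tertiary carbinol at C1, bearing the (Z)-2-methoxyvinyl arm and the C6 Z-propenyl arm (C1 epimeric)
Conditions: n-BuLi, THF, −78 °C (Sn/Li exchange); CeCl3; then **15**, −78→−20 °C
Reagents that add atoms: the (Z)-2-methoxyvinyl unit from **16**, CCCC[Sn](CCCC)(CCCC)/C=C\OC (also listed as reactant)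
Why: 1,2-Addition of an organocerium, which tolerates hindered enolizable ketones; it builds the 3-oxy-1,5-diene for the Cope, and the C1 configuration is irrelevant.

**Step 11**
Reactants: **17**
Product: **18** cyclodecenone: C1 ketone, (3R,4R)-OMe/Me, (E)-C5=C6
Conditions: KH, 18-crown-6, THF, 0→25 °C; then sat. NH4Cl at −78 °C
Reagents that add atoms: none
Why: Anionic oxy-Cope ring expansion (6→10) through a chair transition state fused trans to the cyclohexane, with C7 equatorial, which gives the E-C5=C6 alkene. **Proposed new method:** with the (Z,Z)-termini and the fixed C6 configuration of **15**, OMe and Me are axial in the chair, which gives 3R,4R (anti-ring trans). The closest known reaction is the Evans–Golob anionic oxy-Cope ring expansion of 1,2-divinylcyclohexanols to cyclodecenones; the C1 enolate is protonated to the ketone and C6 chirality is transferred into C3/C4.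

**Step 12**
Reactants: **18**
Product: **19** primary allylic alcohol (C12–OH)
Conditions: CSA (cat.), MeOH/CH2Cl2, 0 °C
Reagents that add atoms: none
Why: Acid-catalysed methanolysis cleaves the primary TBS ether selectively over the secondary C8 and tertiary C10 TBS ethers.

**Step 13**
Reactants: **19**
Product: **20** α-substituted acrolein (C12 aldehyde)
Conditions: MnO2, CH2Cl2, 25 °C
Reagents that add atoms: none
Why: MnO2 oxidizes allylic alcohols selectively; no other free OH is present and the silyl ethers and alkene survive.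

**Step 14**
Reactants: **20**; **21** sodium chlorite
Product: **22** 2-substituted acrylic acid (C12 acid)
Conditions: NaClO2, NaH2PO4, 2-methyl-2-butene, tBuOH/H2O, 25 °C
Reagents that add atoms: sodium chlorite (**21**), [Na+].[O-]Cl=O (O source)
Why: Pinnick oxidation; 2-methyl-2-butene scavenges HOCl so the C5=C6 alkene is not chlorinated.

**Step 15**
Reactants: **22**; **23** iodine
Product: **24** trans-fused α-methylene-γ-lactone (C6–O, C5–I)
Conditions: I2, NaHCO3, MeCN/H2O, 0 °C
Reagents that add atoms: iodine (**23**), II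
Why: Iodolactonization by anti addition of I and carboxylate across the E-alkene, with 5-exo closure onto C6 from the C7 tether. **Proposed new method:** acyclic γ,δ-unsaturated acids with a β-substituent and an E-alkene give 4,5-trans lactones, which here means O6 trans to C11; the closest known reaction is the Bartlett–Barnett iodolactonization, applied to an acrylic acid and a medium-ring E-alkene that directly gives the α-methylene lactone.

**Step 16**
Reactants: **24**
Product: **25** lactone with CH2 at C5
Conditions: Bu3SnH, Et3B/air, benzene, 25 °C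
Reagents that add atoms: none
Why: Radical deiodination; stannyl radicals abstract I from the secondary iodide much faster than they add to the acrylate. C5 becomes CH2, so no stereocentre is set.

**Step 17**
Reactants: **25**
Product: **26** C8-OH, C10-OH keto-lactone
Conditions: HF·pyridine, THF/pyridine, 25→40 °C
Reagents that add atoms: none
Why: Acidic fluoride removes both remaining TBS ethers without causing base-mediated α-ketol rearrangement or β-elimination.

**Step 18**
Reactants: **26**; **27** angelic acid
Product: **28** C8 angelate, C10-OH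
Conditions: angelic acid, 2,4,6-trichlorobenzoyl chloride, Et3N, THF; then DMAP, toluene, 25 °C
Reagents that add atoms: angelic acid (**27**), C/C=C(/C)C(=O)O (also listed as reactant)
Why: Yamaguchi esterification acylates only the secondary C8–OH (the tertiary C10–OH is unreactive) and retains the Z-alkene of the angelate.

**Step 19**
Reactants: **28**; **29** acetic anhydride
Product: **30** target
Conditions: Ac2O, Sc(OTf)3 (5 mol%), MeCN, 0→25 °C
Reagents that add atoms: acetic anhydride (**29**), CC(=O)OC(C)=O
Why: Lewis-acid-catalysed acetylation of the hindered tertiary α-ketol; no stereocentre is affected.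

## Compound list

| # | Name | SMILES | Role |
|---|---|---|---|
| 1 | (R)-(−)-carvone | CC1=CC[C@H](CC1=O)C(C)=C | starting material |
| 2 | tert-butyl hydroperoxide | CC(C)(C)OO | starting material (reagent) |
| 3 | (R)-10-hydroxycarvone | CC1=CC[C@H](CC1=O)C(=C)CO | intermediate |
| 4 | TBSCl | CC(C)(C)[Si](C)(C)Cl | starting material (reagent) |
| 5 | 10-OTBS carvone | CC1=CC[C@H](CC1=O)C(=C)CO[Si](C)(C)C(C)(C)C | intermediate |
| 6 | dioxygen | O=O | starting material (reagent) |
| 7 | α-hydroxy-β,γ-enone (C10–OH, C8=C9) | O=C1C[C@H](C(=C)CO[Si](C)(C)C(C)(C)C)C=C[C@@]1(C)O | intermediate |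
| 8 | C8,C9-epoxy ketone | O=C1C[C@H](C(=C)CO[Si](C)(C)C(C)(C)C)[C@H]2O[C@H]2[C@@]1(C)O | intermediate |
| 9 | triol (C1 epimeric) | OC1C[C@H](C(=C)CO[Si](C)(C)C(C)(C)C)[C@@H](O)C[C@@]1(C)O | intermediate |
| 10 | C8-OTBS diol (C1 epimeric) | OC1C[C@H](C(=C)CO[Si](C)(C)C(C)(C)C)[C@@H](O[Si](C)(C)C(C)(C)C)C[C@@]1(C)O | intermediate |
| 11 | C1 ketone, free C10–OH | O=C1C[C@H](C(=C)CO[Si](C)(C)C(C)(C)C)[C@@H](O[Si](C)(C)C(C)(C)C)C[C@@]1(C)O | intermediate |
| 12 | TBSOTf | CC(C)(C)[Si](C)(C)OS(=O)(=O)C(F)(F)F | starting material (reagent) |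
| 13 | tris-TBS ketone | O=C1C[C@H](C(=C)CO[Si](C)(C)C(C)(C)C)[C@@H](O[Si](C)(C)C(C)(C)C)C[C@@]1(C)O[Si](C)(C)C(C)(C)C | intermediate |
| 14 | (Z)-1-bromopropene | C/C=C\Br | starting material |
| 15 | C6-(Z)-propenyl ketone | O=C1[C@@H](/C=C\C)[C@H](C(=C)CO[Si](C)(C)C(C)(C)C)[C@@H](O[Si](C)(C)C(C)(C)C)C[C@@]1(C)O[Si](C)(C)C(C)(C)C | intermediate |
| 16 | (Z)-1-methoxy-2-(tributylstannyl)ethene | CCCC[Sn](CCCC)(CCCC)/C=C\OC | starting material |
| 17 | 1-(Z-2-methoxyvinyl)-2-(Z-propenyl)cyclohexanol (C1 epimeric) | OC1(/C=C\OC)[C@@H](/C=C\C)[C@H](C(=C)CO[Si](C)(C)C(C)(C)C)[C@@H](O[Si](C)(C)C(C)(C)C)C[C@@]1(C)O[Si](C)(C)C(C)(C)C | intermediate |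
| 18 | ring-expanded cyclodecenone | O=C1C[C@@H](OC)[C@H](C)/C=C/[C@H](C(=C)CO[Si](C)(C)C(C)(C)C)[C@@H](O[Si](C)(C)C(C)(C)C)C[C@@]1(C)O[Si](C)(C)C(C)(C)C | intermediate |
| 19 | primary allylic alcohol | O=C1C[C@@H](OC)[C@H](C)/C=C/[C@H](C(=C)CO)[C@@H](O[Si](C)(C)C(C)(C)C)C[C@@]1(C)O[Si](C)(C)C(C)(C)C | intermediate |
| 20 | α-substituted acrolein | O=C1C[C@@H](OC)[C@H](C)/C=C/[C@H](C(=C)C=O)[C@@H](O[Si](C)(C)C(C)(C)C)C[C@@]1(C)O[Si](C)(C)C(C)(C)C | intermediate |
| 21 | sodium chlorite | [Na+].[O-]Cl=O | starting material (reagent) |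
| 22 | acrylic acid | O=C1C[C@@H](OC)[C@H](C)/C=C/[C@H](C(=C)C(=O)O)[C@@H](O[Si](C)(C)C(C)(C)C)C[C@@]1(C)O[Si](C)(C)C(C)(C)C | intermediate |
| 23 | iodine | II | starting material (reagent) |
| 24 | iodolactone | O=C1C[C@@H](OC)[C@H](C)[C@@H](I)[C@H]2OC(=O)C(=C)[C@@H]2[C@@H](O[Si](C)(C)C(C)(C)C)C[C@@]1(C)O[Si](C)(C)C(C)(C)C | intermediate |
| 25 | deiodinated lactone | O=C1C[C@@H](OC)[C@H](C)C[C@H]2OC(=O)C(=C)[C@@H]2[C@@H](O[Si](C)(C)C(C)(C)C)C[C@@]1(C)O[Si](C)(C)C(C)(C)C | intermediate |
| 26 | keto-diol lactone | O=C1C[C@@H](OC)[C@H](C)C[C@H]2OC(=O)C(=C)[C@@H]2[C@@H](O)C[C@@]1(C)O | intermediate |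
| 27 | angelic acid | C/C=C(/C)C(=O)O | starting material |
| 28 | C8 angelate | O=C1C[C@@H](OC)[C@H](C)C[C@H]2OC(=O)C(=C)[C@@H]2[C@@H](OC(=O)/C(C)=C\C)C[C@@]1(C)O | intermediate |
| 29 | acetic anhydride | CC(=O)OC(C)=O | starting material (reagent) |
| 30 | target | O=C1C[C@@H](OC)[C@H](C)C[C@H]2OC(=O)C(=C)[C@@H]2[C@@H](OC(=O)/C(C)=C\C)C[C@@]1(C)OC(C)=O | target |

## Totals

Total steps: 19. Longest linear sequence: 19 (from carvone; the other components are bought reagents).

**Three steps most likely to fail**

1. **Step 11 (oxy-Cope).** Risks are β-methoxide E1cB elimination from the enolate, a boat transition state giving the wrong C3/C4 relationship or a Z-C5=C6 alkene, and failure of the hindered Step 10 precursor. Fallback (changes approach): build the ring from an acyclic precursor. Set C3/C4 by an Evans syn-aldol and C8/C7 by Felkin-controlled aldol, then close the 10-ring and the lactone together by intramolecular Nozaki–Hiyama–Kishi allylation (or RCM at C5=C6).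
2. **Step 3 (deconjugative α-hydroxylation).** Risks are α′ versus γ-deprotonation, facial selectivity at C10, and α-ketol rearrangement under KOtBu. Fallback (changes approach): Re2O7-catalysed 1,3-transposition of carvone-derived material to 4-hydroxycarvone (the γ-hydroxy-enone), TBS protection, then Stryker conjugate reduction and Davis-oxaziridine hydroxylation of the C1/C10 enolate, with C8–OTBS and C7 directing the face.
3. **Step 15 (iodolactonization).** Risks are 6-endo versus 5-exo closure, the cis-fused lactone, and the poor nucleophilicity of the acrylic acid. Fallback (changes approach): epoxidize C5=C6 and cyclize the epoxy acid under Brønsted acid (5-exo opening at C6 with inversion), then remove the C5–OH by Barton–McCombie deoxygenation.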